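**Retrosynthetic overview**
1. Target 36 ⇒ diene 35 by ring-closing metathesis (C4=C5; the ten-membered carbocycle is closed last). The C8 isovalerate comes from Mitsunobu inversion of the 8S alcohol 33.
2. 33 ⇒ aldehyde 20 + bromobutenolide 31. The key C7–C8 bond is made by an intermolecular zinc Barbier carbonyl allylation, which also unveils the α-methylene-γ-lactone and sets C7 and C8.
3. 20 ⇒ methyl ketone 12 + methacrolein (aldol, oxidation, acid cyclodehydration to the 3(2H)-furanone). C10 comes from (R)-lactic acid by Seebach alkylation.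
4. 31 ⇒ Z-iodo allylic alcohol 28 (carbonylative lactonisation) ⇒ acrolein + silyl propargyl ether, with C6 set by lipase resolution.
5. Ring order: furanone, then butenolide (recast as the α-methylene lactone in the coupling), then the ten-membered ring.

Assumption: the SMILES is read as the (4Z,6R,7R,8R,10S) isomer in germacrane numbering (C6 lactone carbinol, C7 ring fusion, C8 ester carbinol, C10 quaternary ether carbon), and (R)-lactic acid is taken as a commercial material.

**Aldehyde fragment 20**

Step 1
Reactants: 1 (R)-lactic acid; 2 pivalaldehyde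
Product: 3 (2R,5R)-2-tert-butyl-5-methyl-1,3-dioxolan-4-one (cis)
Conditions: cat. TsOH·H2O, cat. H2SO4, pentane, reflux (Dean–Stark); recrystallise from pentane at −78 °C
Reagents that add atoms: none
Why: Acid-catalysed acetalisation with removal of water gives the dioxolanone, and the cis isomer is the thermodynamic product that crystallises, so the new acetal centre stores the lactate configuration.

Step 2
Reactants: 3; 4 allyl bromide
Product: 6 (2R,5S)-2-tert-butyl-5-methyl-5-(prop-2-en-1-yl)-1,3-dioxolan-4-one, via lithium enolate 5 (not isolated)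
Conditions: LiN(i-Pr)2, THF, −78 °C; then 4, −78 → −30 °C
Reagents that add atoms: none
Why: Seebach self-regeneration-of-stereocentres alkylation: the planar enolate is allylated on the face anti to the tert-butyl group, so allyl takes the place of the former hydrogen and the quaternary centre (later C10) is fixed as S.

Step 3
Reactants: 6
Product: 7 (2S)-2-hydroxy-N-methoxy-N,2-dimethylpent-4-enamide
Conditions: MeNH(OMe)·HCl, i-PrMgCl, THF, −20 → 0 °C
Reagents that add atoms: N,O-dimethylhydroxylamine hydrochloride, CNOC.Cl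
Why: Weinreb amide formation by aminolysis of the activated acylal ester with the magnesium amide opens the ring and the hemiacetal alkoxide expels pivalaldehyde, leaving the quaternary centre untouched.

Step 4
Reactants: 7
Product: 9 (2S)-2,4-dihydroxy-N-methoxy-N,2-dimethylbutanamide, via aldehyde 8 (not isolated)
Conditions: O3, CH2Cl2/MeOH, −78 °C; then NaBH4, −78 → 0 °C; silylate without delay
Reagents that add atoms: ozone, [O-][O+]=O
Why: Ozonolysis with in situ borohydride reduction turns the allyl group into the 2-hydroxyethyl arm (C9–C8), the Weinreb amide being inert to NaBH4 at low temperature.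

Step 5
Reactants: 9
Product: 10 (2S)-4-[(tert-butyldiphenylsilyl)oxy]-2-hydroxy-N-methoxy-N,2-dimethylbutanamide
Conditions: TBDPSCl, imidazole, CH2Cl2, 0 °C → rt
Reagents that add atoms: tert-butyl(chloro)diphenylsilane, CC(C)(C)[Si](Cl)(c1ccccc1)c1ccccc1
Why: Silyl ether formation is selective for the primary hydroxyl because the tertiary α-hydroxyl is far too hindered for TBDPSCl.

Step 6
Reactants: 10
Product: 11 (3S)-5-[(tert-butyldiphenylsilyl)oxy]-3-hydroxy-3-methylpentan-2-one
Conditions: MeMgBr (3 equiv), THF, 0 °C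
Reagents that add atoms: methylmagnesium bromide, C[Mg]Br
Why: Weinreb ketone synthesis: the chelated tetrahedral magnesium intermediate stops the addition at the methyl ketone, one equivalent of MeMgBr being spent on the free hydroxyl.

Step 7
Reactants: 11
Product: 12 (3S)-5-[(tert-butyldiphenylsilyl)oxy]-3-methyl-3-[(trimethylsilyl)oxy]pentan-2-one
Conditions: 1-(trimethylsilyl)imidazole, CH2Cl2, rt
Reagents that add atoms: 1-(trimethylsilyl)imidazole, C[Si](C)(C)n1ccnc1
Why: Silylation of the tertiary α-ketol with a powerful neutral silyl donor gives the trimethylsilyl ether without enolising the ketone.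

Step 8
Reactants: 12; 13 methacrolein
Product: 15 (6S)-8-[(tert-butyldiphenylsilyl)oxy]-3-hydroxy-2,6-dimethyl-6-[(trimethylsilyl)oxy]oct-1-en-5-one (both C3 epimers), via lithium enolate 14 (not isolated)
Conditions: LiN(i-Pr)2, THF, −78 °C; then 13, −78 °C
Reagents that add atoms: none
Why: Directed aldol addition: the ketone can enolise only at its methyl group and the lithium enolate adds 1,2 to the α-branched enal at −78 °C, the new carbinol centre being oxidised away in step 9 so its configuration is irrelevant.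

Step 9
Reactants: 15
Product: 16 (6S)-8-[(tert-butyldiphenylsilyl)oxy]-2,6-dimethyl-6-[(trimethylsilyl)oxy]oct-1-ene-3,5-dione (enolised)
Conditions: Dess–Martin periodinane, pyridine, CH2Cl2, 0 °C → rt
Reagents that add atoms: none
Why: Dess–Martin oxidation of the β-hydroxy ketone gives the 1,3-diketone under buffered conditions that spare both silyl ethers.

Step 10
Reactants: 16
Product: 18 (2S)-2-{2-[(tert-butyldiphenylsilyl)oxy]ethyl}-2-methyl-5-(prop-1-en-2-yl)furan-3(2H)-one, via hydroxy diketone 17 (not isolated)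
Conditions: 0.5 M aq. HCl, THF, rt
Reagents that add atoms: none
Why: Acid cleaves the labile tertiary trimethylsilyl ether and the freed hydroxyl adds to the distal C3 carbonyl, dehydration giving the 3(2H)-furanone (acid-catalysed cyclodehydration of an α'-hydroxy 1,3-diketone) while the TBDPS ether survives.

Step 11
Reactants: 18
Product: 19 (2S)-2-(2-hydroxyethyl)-2-methyl-5-(prop-1-en-2-yl)furan-3(2H)-one
Conditions: HF·pyridine, pyridine, THF, 0 °C → rt
Reagents that add atoms: none
Why: Buffered fluoride desilylation removes the TBDPS group without strong base, which the furanone tolerates.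

Step 12
Reactants: 19
Product: 20 [(2S)-2-methyl-3-oxo-5-(prop-1-en-2-yl)-2,3-dihydrofuran-2-yl]acetaldehyde
Conditions: Dess–Martin periodinane, CH2Cl2, 0 °C → rt; used at once
Reagents that add atoms: none
Why: Dess–Martin oxidation gives the β-furanyloxy aldehyde under non-basic conditions, avoiding retro-oxa-Michael opening at the quaternary centre.

**Bromobutenolide fragment 31**

Step 13
Reactants: 21 tert-butyldimethyl(prop-2-yn-1-yloxy)silane; 22 acrolein
Product: 24 rac-6-[(tert-butyldimethylsilyl)oxy]hex-1-en-4-yn-3-ol, via lithium acetylide 23 (not isolated)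
Conditions: n-BuLi, THF, −78 °C; then 22, −78 °C
Reagents that add atoms: none
Why: 1,2-Addition of the lithium acetylide to acrolein at low temperature gives the racemic vinyl alkynyl carbinol.

Step 14
Reactants: 24
Product: 25 (3R)-6-[(tert-butyldimethylsilyl)oxy]hex-1-en-4-yn-3-yl acetate
Conditions: immobilised Candida antarctica lipase B, vinyl acetate, hexane, 30 °C, to ca. 50% conversion
Reagents that add atoms: vinyl acetate, C=COC(C)=O
Why: Lipase-catalysed kinetic resolution by transesterification: following the Kazlauskas rule (vinyl as medium group, silyloxypropynyl as large group) the enzyme acetylates the 3R enantiomer, and the unreacted 3S half of 24 is removed by chromatography.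

Step 15
Reactants: 25
Product: 26 (3R)-6-[(tert-butyldimethylsilyl)oxy]hex-1-en-4-yn-3-ol
Conditions: K2CO3 (cat.), MeOH, 0 °C
Reagents that add atoms: none
Why: Base-catalysed transesterification (methanolysis) frees the 3R alcohol without touching the silyl ether or the stereocentre.

Step 16
Reactants: 26
Product: 28 (3R,4Z)-6-[(tert-butyldimethylsilyl)oxy]-5-iodohexa-1,4-dien-3-ol, via alkenylalanate 27 (not isolated)
Conditions: NaAlH2(OCH2CH2OMe)2, THF, 0 °C; then I2, −78 °C
Reagents that add atoms: iodine, II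
Why: Hydroxyl-directed trans-hydroalumination places hydride on the proximal alkyne carbon and aluminium on the distal one in a five-membered alanate, and iodinolysis with retention gives the Z-iodoalkene with iodine cis to the carbinol carbon.

Step 17
Reactants: 28
Product: 29 (5R)-3-{[(tert-butyldimethylsilyl)oxy]methyl}-5-ethenylfuran-2(5H)-one
Conditions: PdCl2(PPh3)2 (5 mol%), CO (1 atm), K2CO3, THF, rt
Reagents that add atoms: carbon monoxide, [C-]#[O+]
Why: Palladium-catalysed carbonylative lactonisation: oxidative addition to the C–I bond, CO insertion and capture of the acylpalladium by the cis hydroxyl close the butenolide with the C5 stereocentre unchanged.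

Step 18
Reactants: 29
Product: 30 (5R)-5-ethenyl-3-(hydroxymethyl)furan-2(5H)-one
Conditions: HF·pyridine, THF, 0 °C
Reagents that add atoms: none
Why: Acidic fluoride desilylation cleaves the primary silyl ether while the base-sensitive 5-vinylbutenolide stays intact.

Step 19
Reactants: 30
Product: 31 (5R)-3-(bromomethyl)-5-ethenylfuran-2(5H)-one
Conditions: CBr4, PPh3, CH2Cl2, 0 °C
Reagents that add atoms: tetrabromomethane, BrC(Br)(Br)Br
Why: The Appel reaction converts the primary allylic alcohol to the bromide under neutral conditions by SN2 displacement of the alkoxyphosphonium.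

**Coupling and endgame**

Step 20
Reactants: 20; 31
Product: 33 (4R,5R)-5-ethenyl-4-{(1S)-1-hydroxy-2-[(2S)-2-methyl-3-oxo-5-(prop-1-en-2-yl)-2,3-dihydrofuran-2-yl]ethyl}-3-methylideneoxolan-2-one, via allylzinc bromide 32 (not isolated)
Conditions: Zn dust, THF/sat. aq. NH4Cl, 0 °C → rt
Reagents that add atoms: none
Why: Key fragment union by Barbier-type carbonyl allylation: the allylzinc reagent attacks the aldehyde through its ring γ-carbon in a closed chair transition state on the face anti to the C5 vinyl group, which gives the 4,5-trans α-methylene lactone (C7 R) and, for this E-configured cyclic allylmetal, the anti carbinol (C8 S).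

Step 21
Reactants: 33; 34 isovaleric acid
Product: 35 (1R)-1-[(2R,3R)-2-ethenyl-4-methylidene-5-oxooxolan-3-yl]-2-[(2S)-2-methyl-3-oxo-5-(prop-1-en-2-yl)-2,3-dihydrofuran-2-yl]ethyl 3-methylbutanoate
Conditions: PPh3, diisopropyl azodicarboxylate (betaine pre-formed), 34, toluene, 0 °C → rt
Reagents that add atoms: none
Why: Mitsunobu esterification: isovalerate displaces the alkoxyphosphonium of the secondary carbinol by SN2 with inversion, converting C8 from S to the required R while installing the ester.

Step 22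
Reactants: 35
Product: 36 target, (4Z,6R,7R,8R,10S)-8-(3-methylbutanoyloxy)-1-oxo-3,10-epoxygermacra-2,4,11(13)-trien-12,6-olide
Conditions: second-generation Hoveyda–Grubbs catalyst (20 mol%), toluene, 80 °C, 1 mM
Reagents that add atoms: none
Why: Ring-closing metathesis: ruthenium loads at the monosubstituted vinyl group and closes onto the isopropenyl group, releasing ethene and forming the ten-membered ring, whose bridged furanone allows only the Z trisubstituted C4=C5 alkene.

**Compound list**
1 | (R)-lactic acid | C[C@@H](O)C(=O)O | starting material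
2 | pivalaldehyde | CC(C)(C)C=O | starting material
3 | (2R,5R)-2-tert-butyl-5-methyl-1,3-dioxolan-4-one | C[C@H]1O[C@@H](C(C)(C)C)OC1=O | intermediate
4 | allyl bromide | C=CCBr | starting material
5 | lithium (2R)-2-tert-butyl-5-methyl-1,3-dioxol-4-olate (enolate of 3) | CC1=C(O[Li])O[C@H](C(C)(C)C)O1 | intermediate (not isolated)
6 | (2R,5S)-2-tert-butyl-5-methyl-5-(prop-2-en-1-yl)-1,3-dioxolan-4-one | C=CC[C@]1(C)O[C@@H](C(C)(C)C)OC1=O | intermediate
7 | (2S)-2-hydroxy-N-methoxy-N,2-dimethylpent-4-enamide | C=CC[C@](C)(O)C(=O)N(C)OC | intermediate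
8 | (2S)-2-hydroxy-N-methoxy-N,2-dimethyl-4-oxobutanamide | O=CC[C@](C)(O)C(=O)N(C)OC | intermediate (not isolated)
9 | (2S)-2,4-dihydroxy-N-methoxy-N,2-dimethylbutanamide | OCC[C@](C)(O)C(=O)N(C)OC | intermediate
10 | (2S)-4-[(tert-butyldiphenylsilyl)oxy]-2-hydroxy-N-methoxy-N,2-dimethylbutanamide | CC(C)(C)[Si](c1ccccc1)(c1ccccc1)OCC[C@](C)(O)C(=O)N(C)OC | intermediate
11 | (3S)-5-[(tert-butyldiphenylsilyl)oxy]-3-hydroxy-3-methylpentan-2-one | CC(C)(C)[Si](c1ccccc1)(c1ccccc1)OCC[C@](C)(O)C(C)=O | intermediate
12 | (3S)-5-[(tert-butyldiphenylsilyl)oxy]-3-methyl-3-[(trimethylsilyl)oxy]pentan-2-one | CC(C)(C)[Si](c1ccccc1)(c1ccccc1)OCC[C@](C)(O[Si](C)(C)C)C(C)=O | intermediate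
13 | methacrolein | CC(=C)C=O | starting material
14 | lithium enolate of 12 (methyl side) | CC(C)(C)[Si](c1ccccc1)(c1ccccc1)OCC[C@](C)(O[Si](C)(C)C)C(=C)O[Li] | intermediate (not isolated)
15 | (6S)-8-[(tert-butyldiphenylsilyl)oxy]-3-hydroxy-2,6-dimethyl-6-[(trimethylsilyl)oxy]oct-1-en-5-one, both C3 epimers | CC(C)(C)[Si](c1ccccc1)(c1ccccc1)OCC[C@](C)(O[Si](C)(C)C)C(=O)CC(O)C(C)=C | intermediate
16 | (6S)-8-[(tert-butyldiphenylsilyl)oxy]-2,6-dimethyl-6-[(trimethylsilyl)oxy]oct-1-ene-3,5-dione | CC(C)(C)[Si](c1ccccc1)(c1ccccc1)OCC[C@](C)(O[Si](C)(C)C)C(=O)CC(=O)C(C)=C | intermediate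
17 | (6S)-8-[(tert-butyldiphenylsilyl)oxy]-6-hydroxy-2,6-dimethyloct-1-ene-3,5-dione | CC(C)(C)[Si](c1ccccc1)(c1ccccc1)OCC[C@](C)(O)C(=O)CC(=O)C(C)=C | intermediate (not isolated)
18 | (2S)-2-{2-[(tert-butyldiphenylsilyl)oxy]ethyl}-2-methyl-5-(prop-1-en-2-yl)furan-3(2H)-one | CC(C)(C)[Si](c1ccccc1)(c1ccccc1)OCC[C@]1(C)OC(C(C)=C)=CC1=O | intermediate
19 | (2S)-2-(2-hydroxyethyl)-2-methyl-5-(prop-1-en-2-yl)furan-3(2H)-one | OCC[C@]1(C)OC(C(C)=C)=CC1=O | intermediate
20 | [(2S)-2-methyl-3-oxo-5-(prop-1-en-2-yl)-2,3-dihydrofuran-2-yl]acetaldehyde | O=CC[C@]1(C)OC(C(C)=C)=CC1=O | intermediate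
21 | tert-butyldimethyl(prop-2-yn-1-yloxy)silane | C#CCO[Si](C)(C)C(C)(C)C | starting material
22 | acrolein | C=CC=O | starting material
23 | lithium acetylide of 21 | [Li]C#CCO[Si](C)(C)C(C)(C)C | intermediate (not isolated)
24 | rac-6-[(tert-butyldimethylsilyl)oxy]hex-1-en-4-yn-3-ol | C=CC(O)C#CCO[Si](C)(C)C(C)(C)C | intermediate
25 | (3R)-6-[(tert-butyldimethylsilyl)oxy]hex-1-en-4-yn-3-yl acetate | C=C[C@@H](OC(C)=O)C#CCO[Si](C)(C)C(C)(C)C | intermediate
26 | (3R)-6-[(tert-butyldimethylsilyl)oxy]hex-1-en-4-yn-3-ol | C=C[C@@H](O)C#CCO[Si](C)(C)C(C)(C)C | intermediate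
27 | sodium cyclic alkenylalanate (five-membered O–Al–C ring, two 2-methoxyethoxy ligands on Al) | [Na+].COCCO[Al-]1(OCCOC)O[C@H](C=C)C=C1CO[Si](C)(C)C(C)(C)C | intermediate (not isolated)
28 | (3R,4Z)-6-[(tert-butyldimethylsilyl)oxy]-5-iodohexa-1,4-dien-3-ol | C=C[C@@H](O)/C=C(\I)CO[Si](C)(C)C(C)(C)C | intermediate
29 | (5R)-3-{[(tert-butyldimethylsilyl)oxy]methyl}-5-ethenylfuran-2(5H)-one | C=C[C@H]1OC(=O)C(CO[Si](C)(C)C(C)(C)C)=C1 | intermediate
30 | (5R)-5-ethenyl-3-(hydroxymethyl)furan-2(5H)-one | C=C[C@H]1OC(=O)C(CO)=C1 | intermediate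
31 | (5R)-3-(bromomethyl)-5-ethenylfuran-2(5H)-one | C=C[C@H]1OC(=O)C(CBr)=C1 | intermediate
32 | allylzinc bromide from 31 | Br[Zn]CC1=C[C@@H](C=C)OC1=O | intermediate (not isolated)
33 | (4R,5R)-5-ethenyl-4-{(1S)-1-hydroxy-2-[(2S)-2-methyl-3-oxo-5-(prop-1-en-2-yl)-2,3-dihydrofuran-2-yl]ethyl}-3-methylideneoxolan-2-one | C=C1C(=O)O[C@H](C=C)[C@H]1[C@@H](O)C[C@]2(C)OC(C(C)=C)=CC2=O | intermediate
34 | isovaleric acid (3-methylbutanoic acid) | CC(C)CC(=O)O | starting material
35 | (1R)-1-[(2R,3R)-2-ethenyl-4-methylidene-5-oxooxolan-3-yl]-2-[(2S)-2-methyl-3-oxo-5-(prop-1-en-2-yl)-2,3-dihydrofuran-2-yl]ethyl 3-methylbutanoate | C=C1C(=O)O[C@H](C=C)[C@H]1[C@H](OC(=O)CC(C)C)C[C@]2(C)OC(C(C)=C)=CC2=O | intermediate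
36 | (4Z,6R,7R,8R,10S)-8-(3-methylbutanoyloxy)-1-oxo-3,10-epoxygermacra-2,4,11(13)-trien-12,6-olide | C=C1C(=O)O[C@@H]2/C=C(/C)C3=CC(=O)[C@](C)(C[C@@H](OC(=O)CC(C)C)[C@@H]12)O3 | target

**Totals and risks**
Total step count: 22. Longest linear sequence: 15 steps (steps 1–12, then 20–22).

Step 22 (ring-closing metathesis) is the most likely to fail, because the ring is strained, the isopropenyl partner is hindered and electron-poor, and dimerisation through the vinyl group competes. The fallback sets out from 33 and closes the ring before the ester is installed: the free 8S alcohol is treated with the second-generation Hoveyda–Grubbs catalyst at high dilution to give the macrocyclic alcohol (4Z,6R,7R,8S,10S)-8-hydroxy-1-oxo-3,10-epoxygermacra-2,4,11(13)-trien-12,6-olide F1. Its smaller, hydrogen-bond-donating C8 substituent of opposite configuration changes the conformational bias of the open chain. F1 is then esterified with inversion by a Mitsunobu reaction with 34 (PPh3, diisopropyl azodicarboxylate), and the route is rejoined at 36.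

Step 21 (Mitsunobu with isovaleric acid) is second: the carbinol is flanked by a ring methine and a neopentyl-type methylene, the acid is only weakly acidic, and elimination towards the allylic C7–H can compete. The fallback sets out from 33 and separates inversion from acylation. Inversion is done with the small, more acidic formic acid (PPh3, diisopropyl azodicarboxylate) to give (1R)-1-[(2R,3R)-2-ethenyl-4-methylidene-5-oxooxolan-3-yl]-2-[(2S)-2-methyl-3-oxo-5-(prop-1-en-2-yl)-2,3-dihydrofuran-2-yl]ethyl formate F2. The formate is cleaved with KHCO3 in MeOH at 0 °C, which does not touch the methylene lactone, to give (4R,5R)-5-ethenyl-4-{(1R)-1-hydroxy-2-[(2S)-2-methyl-3-oxo-5-(prop-1-en-2-yl)-2,3-dihydrofuran-2-yl]ethyl}-3-methylideneoxolan-2-one F3. F3 is acylated with retention by 3-methylbutanoic anhydride and 4-(dimethylamino)pyridine, and the route is rejoined at 35.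

Step 17 (carbonylative lactonisation) is third: the γ-hydrogen of a 5-vinylbutenolide is acidic, so K2CO3 can erode the C5 stereocentre or move the vinyl double bond into conjugation. The fallback sets out from 28 and makes the C–C bond through an organolithium instead of palladium. The hydroxyl is deprotonated with MeLi, iodine–lithium exchange is done with t-BuLi (2 equiv) at −78 °C, and the vinyllithium is quenched with CO2 to give (2Z,4R)-2-{[(tert-butyldimethylsilyl)oxy]methyl}-4-hydroxyhexa-2,5-dienoic acid F4. F4 lactonises on acidic work-up, so the butenolide never meets base, and the route is rejoined at 29.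

**Further compounds**
F1 | step 22 | (4Z,6R,7R,8S,10S)-8-hydroxy-1-oxo-3,10-epoxygermacra-2,4,11(13)-trien-12,6-olide | C=C1C(=O)O[C@@H]2/C=C(/C)C3=CC(=O)[C@](C)(C[C@H](O)[C@@H]12)O3
F2 | step 21 | (1R)-1-[(2R,3R)-2-ethenyl-4-methylidene-5-oxooxolan-3-yl]-2-[(2S)-2-methyl-3-oxo-5-(prop-1-en-2-yl)-2,3-dihydrofuran-2-yl]ethyl formate | C=C1C(=O)O[C@H](C=C)[C@H]1[C@H](OC=O)C[C@]2(C)OC(C(C)=C)=CC2=O
F3 | step 21 | (4R,5R)-5-ethenyl-4-{(1R)-1-hydroxy-2-[(2S)-2-methyl-3-oxo-5-(prop-1-en-2-yl)-2,3-dihydrofuran-2-yl]ethyl}-3-methylideneoxolan-2-one | C=C1C(=O)O[C@H](C=C)[C@H]1[C@H](O)C[C@]2(C)OC(C(C)=C)=CC2=O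
F4 | step 17 | (2Z,4R)-2-{[(tert-butyldimethylsilyl)oxy]methyl}-4-hydroxyhexa-2,5-dienoic acid | C=C[C@@H](O)/C=C(\C(=O)O)CO[Si](C)(C)C(C)(C)C
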